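**Assumption:** the target is read as the (4aR) enantiomer (one enol tautomer drawn). The catalyst enantiomer in step 3 is chosen to deliver the drawn configuration of 8; both enantiomers are commercial. Ring atoms are numbered as in the chromene (O1, C2, C3, C4, C4a, C5–C8, C8a).

## Retrosynthetic overview

1. Target 13 ⇒ open O1–C2 (addition of the C8a enol O–H across a diene) ⇒ monocyclic dienyl trione 12 ⇒ open C6–C5 (Claisen) and C8–C8a (acylation) ⇒ diketone 3 + quaternary malonyl half-chloride 10.
2. Both rings close in one flask from these two open-chain pieces: carbocycle first ([3+3] double acylation), 2H-pyran second.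
3. 10 ⇒ mixed malonate 8. COCl becomes C8a and CO2Et becomes C5, so the C4a configuration set in 8 is carried unchanged into the ring.
4. 8 ⇒ Knoevenagel adduct 6 + prenyl bromide by enantioselective deconjugative α-prenylation (sets the quaternary centre and the dienyl arm together); 6 ⇒ tert-butyl ethyl malonate + prenal.
5. 3 ⇒ 6-methylhept-5-en-2-one + methyl isobutyrate (crossed Claisen).

## Route

Step 1
Reactants: 1 6-methylhept-5-en-2-one; 2 methyl 2-methylpropanoate
Product: 3 2,9-dimethyldec-8-ene-3,5-dione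
Conditions: NaH (2.5 equiv), 2 (2 equiv), DME, reflux; aq. HCl work-up
Reagents that add atoms: none
Why: Crossed Claisen condensation; the methyl-side enolate of the ketone is acylated and the product is held as its β-diketonate, which drives the equilibrium; no stereocentre.

Step 2
Reactants: 4 tert-butyl ethyl malonate; 5 3-methylbut-2-enal
Product: 6 1-tert-butyl 3-ethyl 2-(3-methylbut-2-en-1-ylidene)propanedioate (E/Z mixture)
Conditions: piperidine (0.1 equiv), AcOH (0.1 equiv), PhMe, reflux, Dean–Stark
Reagents that add atoms: none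
Why: Knoevenagel condensation of an enal with a malonate; the E/Z ratio is irrelevant because both isomers give the same anion in step 3.

Step 3
Reactants: 6; 7 1-bromo-3-methylbut-2-ene
Product: 8 1-tert-butyl 3-ethyl (2S)-2-[(1E)-3-methylbuta-1,3-dien-1-yl]-2-(3-methylbut-2-en-1-yl)propanedioate
Conditions: 3,4,5-trifluorophenyl-NAS bromide (5 mol %, the enantiomer that gives 8), CsOH·H2O (3 equiv), 7 (2 equiv), PhMe, −40 °C
Reagents that add atoms: none
Why: Proposed new method: interfacial deprotonation of 6 at a terminal methyl gives a pentadienyl malonate anion that is alkylated by SN2 at the α-carbon (deconjugative alkylation, largest HOMO coefficient, leaves the E-1,3-diene), and the chiral N-spiro ammonium counter-ion differentiates the two faces through the bulky tert-butyl versus small ethyl ester to set the quaternary centre as (S); the closest known reaction is the asymmetric phase-transfer α-alkylation of α-substituted tert-butyl malonates.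

Step 4
Reactants: 8
Product: 10 ethyl (2S,3E)-2-(chlorocarbonyl)-5-methyl-2-(3-methylbut-2-en-1-yl)hexa-3,5-dienoate, via trimethylsilyl ester 9 (not isolated)
Conditions: TMSOTf (1.5 equiv), 2,6-lutidine (2.5 equiv), CH2Cl2, 0 °C; then (COCl)2 (1.5 equiv), DMF (cat.), 0 °C → rt; volatiles removed, used crude
Reagents that add atoms: oxalyl chloride, ClC(=O)C(=O)Cl (the Cl of 10); trimethylsilyl triflate, C[Si](C)(C)OS(=O)(=O)C(F)(F)F (the silyl group of 9 only)
Why: Silyl-triflate cleavage of the tert-butyl ester (loss of isobutene) under lutidine buffer, then silyl ester → acid chloride with the Vilsmeier reagent, both without free protic acid so diene, prenyl and ethyl ester survive; the centre has no α-H and cannot epimerise.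

Step 5
Reactants: 3 2,9-dimethyldec-8-ene-3,5-dione; 10 ethyl (2S,3E)-2-(chlorocarbonyl)-5-methyl-2-(3-methylbut-2-en-1-yl)hexa-3,5-dienoate
Product: 13 (4aR)-7-hydroxy-2,2-dimethyl-4a,8-bis(3-methylbut-2-en-1-yl)-6-(2-methylpropanoyl)-2H-chromen-5(4aH)-one, via open-chain triketo ester 11 (not isolated), via monocyclic dienyl trione 12 (not isolated)
Conditions: 3 (2.2 equiv), LDA (4.4 equiv), THF, −78 → 0 °C; 10 (1.0 equiv), −78 °C → rt, then 45 °C; then AcOH (10 equiv), Pd(PPh3)4 (5 mol %), 50 °C
Reagents that add atoms: none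
Why: Proposed new method: the Hauser–Harris dianion of 3 is acylated at its terminal carbanion by the acid chloride only (C8–C8a), the resulting bis-enolate closes the carbocycle by Claisen attack of C6 on the ethyl ester (C6–C5, biomimetic polyketide cyclisation, O-acylation being reversible), and after acidification Pd–H adds to the 1,3-diene to give a π-allyl complex that the C8a enol oxygen captures at the CMe2 end to close the 2H-pyran while C5=O stays in the chelated β-triketone; the stereocentre is untouched and its sense is retained because COCl and CO2Et react with different carbons of 3; the closest known reactions are β-diketone dianion acylation with Claisen cyclisation of triketo esters and Pd(0)-catalysed addition of acidic O–H groups to 1,3-dienes.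

## Compound list

1 | 6-methylhept-5-en-2-one | CC(=O)CCC=C(C)C | starting material
2 | methyl 2-methylpropanoate (methyl isobutyrate) | COC(=O)C(C)C | starting material
3 | 2,9-dimethyldec-8-ene-3,5-dione | CC(C)C(=O)CC(=O)CCC=C(C)C | intermediate
4 | tert-butyl ethyl malonate | CCOC(=O)CC(=O)OC(C)(C)C | starting material
5 | 3-methylbut-2-enal (prenal) | CC(C)=CC=O | starting material
6 | 1-tert-butyl 3-ethyl 2-(3-methylbut-2-en-1-ylidene)propanedioate (E/Z mixture) | CCOC(=O)C(=CC=C(C)C)C(=O)OC(C)(C)C | intermediate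
7 | 1-bromo-3-methylbut-2-ene (prenyl bromide) | CC(C)=CCBr | starting material
8 | 1-tert-butyl 3-ethyl (2S)-2-[(1E)-3-methylbuta-1,3-dien-1-yl]-2-(3-methylbut-2-en-1-yl)propanedioate | CC(=C)/C=C/[C@@](C(=O)OC(C)(C)C)(CC=C(C)C)C(=O)OCC | intermediate
9 | 1-ethyl 3-trimethylsilyl (2S)-2-[(1E)-3-methylbuta-1,3-dien-1-yl]-2-(3-methylbut-2-en-1-yl)propanedioate (not isolated) | CC(=C)/C=C/[C@@](C(=O)O[Si](C)(C)C)(CC=C(C)C)C(=O)OCC | intermediate
10 | ethyl (2S,3E)-2-(chlorocarbonyl)-5-methyl-2-(3-methylbut-2-en-1-yl)hexa-3,5-dienoate | CC(=C)/C=C/[C@@](C(Cl)=O)(CC=C(C)C)C(=O)OCC | intermediate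
11 | ethyl (2R)-8-methyl-2-[(1E)-3-methylbuta-1,3-dien-1-yl]-2,4-bis(3-methylbut-2-en-1-yl)-3,5,7-trioxononanoate (C-4 epimers and enol forms; not isolated) | CC(=C)/C=C/[C@@](C(=O)C(CC=C(C)C)C(=O)CC(=O)C(C)C)(CC=C(C)C)C(=O)OCC | intermediate
12 | (6R)-3,5-dihydroxy-6-[(1E)-3-methylbuta-1,3-dien-1-yl]-4,6-bis(3-methylbut-2-en-1-yl)-2-(2-methylpropanoyl)cyclohexa-2,4-dien-1-one (not isolated) | CC(C)=CCC1=C(O)[C@@](CC=C(C)C)(/C=C/C(C)=C)C(=O)C(C(=O)C(C)C)=C1O | intermediate
13 | (4aR)-7-hydroxy-2,2-dimethyl-4a,8-bis(3-methylbut-2-en-1-yl)-6-(2-methylpropanoyl)-2H-chromen-5(4aH)-one | CC(C)=CCC1=C2OC(C)(C)C=C[C@@]2(CC=C(C)C)C(=O)C(C(=O)C(C)C)=C1O | target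

## Step count and risks

Total step count: 5. Longest linear sequence: 4 (steps 2 → 3 → 4 → 5; step 1 supplies 3 convergently).

Three steps most likely to fail:

1. Step 5. The Claisen ring closure may stop at the O-acylated enol lactone, and the Pd stage may close onto the C5 oxygen instead of the C8a oxygen or not turn over in the salt-laden mixture. Fallback: set out from 11, now isolated after a cold AcOH quench of the acylation. Treat it with Pd(PPh3)4/AcOH in THF while C5 is still an ester, so that only the C8a enol oxygen can form a six-membered ring. This gives the monocyclic pyran keto ester ethyl (3R)-2-(2,9-dimethyl-6,8-dioxodec-2-en-5-ylidene)-6,6-dimethyl-3-(3-methylbut-2-en-1-yl)-3,6-dihydro-2H-pyran-3-carboxylate F1. LiHMDS in THF then closes the carbocycle by Claisen attack of C6 on the ester, and the route is rejoined at 13.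

2. Step 3. Enantioselectivity and α- versus γ/ε-alkylation of the extended anion are unproven, and hydroxide can cause retro-Knoevenagel cleavage of 6. Fallback: set out from 6 and alkylate without asymmetric induction (NaH, then 7, THF, 0 °C → rt) to the racemic diester rac-1-tert-butyl 3-ethyl 2-[(1E)-3-methylbuta-1,3-dien-1-yl]-2-(3-methylbut-2-en-1-yl)propanedioate F2. Resolve it by preparative chiral SFC into 8 and its enantiomer, the (2R)-diester F3, which is discarded. The route is rejoined at 8.

3. Step 4. The hindered half-ester chloride may not form cleanly or may not survive concentration. Fallback: set out from 8 and hydrolyse the silyl ester 9 on aqueous work-up to the half-acid (2R,3E)-2-(ethoxycarbonyl)-5-methyl-2-(3-methylbut-2-en-1-yl)hexa-3,5-dienoic acid F4. Pd(PPh3)4 (THF, 50 °C) adds the CO2H across the diene to give the lactone ethyl (3S)-6,6-dimethyl-3-(3-methylbut-2-en-1-yl)-2-oxo-3,6-dihydro-2H-pyran-3-carboxylate F5, which replaces the chloride as acyl donor. The dianion of 3 opens the lactone carbonyl (the more electrophilic of the two) to the open-chain hydroxy triketo ester F6. Claisen closure onto the ethyl ester gives the monocyclic hydroxy trione F7, and a CSA quench (CH2Cl2, rt) closes the pyran by cyclodehydration of the (Z)-allylic tertiary alcohol. The route is rejoined at 13.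

## Further compounds

F1 | step 5 | ethyl (3R)-2-(2,9-dimethyl-6,8-dioxodec-2-en-5-ylidene)-6,6-dimethyl-3-(3-methylbut-2-en-1-yl)-3,6-dihydro-2H-pyran-3-carboxylate | CCOC(=O)[C@]1(CC=C(C)C)C=CC(C)(C)OC1=C(CC=C(C)C)C(=O)CC(=O)C(C)C
F2 | step 3 | rac-1-tert-butyl 3-ethyl 2-[(1E)-3-methylbuta-1,3-dien-1-yl]-2-(3-methylbut-2-en-1-yl)propanedioate | CC(=C)/C=C/C(C(=O)OC(C)(C)C)(CC=C(C)C)C(=O)OCC
F3 | step 3 | 1-tert-butyl 3-ethyl (2R)-2-[(1E)-3-methylbuta-1,3-dien-1-yl]-2-(3-methylbut-2-en-1-yl)propanedioate | CC(=C)/C=C/[C@](C(=O)OC(C)(C)C)(CC=C(C)C)C(=O)OCC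
F4 | step 4 | (2R,3E)-2-(ethoxycarbonyl)-5-methyl-2-(3-methylbut-2-en-1-yl)hexa-3,5-dienoic acid | CC(=C)/C=C/[C@@](C(=O)O)(CC=C(C)C)C(=O)OCC
F5 | step 4 | ethyl (3S)-6,6-dimethyl-3-(3-methylbut-2-en-1-yl)-2-oxo-3,6-dihydro-2H-pyran-3-carboxylate | O=C1OC(C)(C)C=C[C@@]1(CC=C(C)C)C(=O)OCC
F6 | step 4 | ethyl (2R)-2-[(1Z)-3-hydroxy-3-methylbut-1-en-1-yl]-8-methyl-2,4-bis(3-methylbut-2-en-1-yl)-3,5,7-trioxononanoate | CCOC(=O)[C@](CC=C(C)C)(/C=C\C(C)(C)O)C(=O)C(CC=C(C)C)C(=O)CC(=O)C(C)C
F7 | step 4 | (6R)-3,5-dihydroxy-6-[(1Z)-3-hydroxy-3-methylbut-1-en-1-yl]-4,6-bis(3-methylbut-2-en-1-yl)-2-(2-methylpropanoyl)cyclohexa-2,4-dien-1-one | CC(C)=CCC1=C(O)[C@@](CC=C(C)C)(/C=C\C(C)(C)O)C(=O)C(C(=O)C(C)C)=C1O
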